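**Assumptions:** The SMILES decodes to the trans-(2R,3R)-2,3-dihydro-1,4-benzodioxine. The CH(CH2OH) carbon sits on the oxygen para to the chromone, next to the OMe, and the CH(aryl) carbon sits on the meta oxygen. Compounds 1, 2, 4 and 9 are taken as catalogue chemicals. If not stocked, 4 and 9 are each one BnBr/K2CO3 step from syringaldehyde and phloroacetophenone.

## Retrosynthetic overview
1. The last step is global O-debenzylation of a tri-O-benzyl flavone.
2. The pyranone ring is formed last, by cyclodehydration of a 1,3-diketone. The diketone comes from a crossed Claisen condensation of an A-ring acetophenone with a benzodioxane methyl ester.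
3. The dioxane ring is formed first, by intramolecular Pd-catalysed aryl C–O coupling of a threo bromoaryl ether. The carbinol configuration is retained, so threo gives trans.
4. The benzylic C–C bond and both stereocentres come from one Evans syn glycolate aldol.
5. The regiochemistry is fixed beforehand by O-alkylating the only phenol of methyl 5-bromovanillate.

## Route

**Step 1**
Reactants: 1, methyl 3-bromo-4-hydroxy-5-methoxybenzoate; 2, (4S)-4-benzyl-3-(chloroacetyl)-1,3-oxazolidin-2-one
Product: 3, methyl 4-{2-[(4S)-4-benzyl-2-oxo-1,3-oxazolidin-3-yl]-2-oxoethoxy}-3-bromo-5-methoxybenzoate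
Conditions: K2CO3, NaI (cat.), MeCN, 50 °C
Reagents that add atoms: compound 2, O=C(CCl)N1[C@@H](Cc2ccccc2)COC1=O
Why: This is a Finkelstein-assisted Williamson etherification (SN2) of the single phenol, which fixes the bond between the para oxygen and the future C-2 and creates no new stereocentre.

**Step 2**
Reactants: 3; 4, 4-(benzyloxy)-3,5-dimethoxybenzaldehyde
Product: 5, methyl 4-({(1R,2S)-1-[4-(benzyloxy)-3,5-dimethoxyphenyl]-3-[(4S)-4-benzyl-2-oxo-1,3-oxazolidin-3-yl]-1-hydroxy-3-oxopropan-2-yl}oxy)-3-bromo-5-methoxybenzoate (Evans-syn adduct)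
Conditions: n-Bu2BOTf, Et3N, CH2Cl2, −78 → 0 °C; then 4, −78 → 0 °C; then pH 7 buffer, MeOH, 30% H2O2, 0 °C
Reagents that add atoms: compound 4, COc1cc(C=O)cc(OC)c1OCc1ccccc1
Why: In this Evans syn glycolate aldol, the Z-boron enolate reacts through a Zimmerman–Traxler chair with one face shielded by the (4S)-benzyl group, which sets both stereocentres (α-S, carbinol-R, syn/threo) in one step.

**Step 3**
Reactants: 5
Product: 6, methyl 4-({(1R,2R)-1-[4-(benzyloxy)-3,5-dimethoxyphenyl]-1,3-dihydroxypropan-2-yl}oxy)-3-bromo-5-methoxybenzoate (threo diol)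
Conditions: NaBH4, THF/H2O (4:1), 0 °C → rt
Reagents that add atoms: none
Why: Borohydride reduces only the activated exocyclic imide carbonyl (reductive auxiliary removal) and leaves the aryl ester and ArBr intact, with no bond to a stereocentre broken (the S→R change is only a CIP priority change).

**Step 4**
Reactants: 6
Product: 7, methyl 4-({(1R,2R)-1-[4-(benzyloxy)-3,5-dimethoxyphenyl]-1-hydroxy-3-(trityloxy)propan-2-yl}oxy)-3-bromo-5-methoxybenzoate
Conditions: TrCl, Et3N, DMAP (cat.), CH2Cl2, rt
Reagents that add atoms: trityl chloride, ClC(c1ccccc1)(c1ccccc1)c1ccccc1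
Why: Sterically controlled tritylation selects the primary OH, which would otherwise also close to a six-membered ring in step 5, and a trityl group cannot migrate under base.

**Step 5**
Reactants: 7
Product: 8, methyl (2R,3R)-3-[4-(benzyloxy)-3,5-dimethoxyphenyl]-8-methoxy-2-[(trityloxy)methyl]-2,3-dihydro-1,4-benzodioxine-6-carboxylate
Conditions: Pd(OAc)2 (5 mol %), 2-(di-tert-butylphosphino)-1,1′-binaphthyl (6 mol %), Cs2CO3, toluene, 80 °C
Reagents that add atoms: none
Why: This Buchwald-type intramolecular aryl C–O coupling forms only the aryl–O bond, so the carbinol configuration is retained and the threo (R,R) ether becomes the trans-(2R,3R) dioxane.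

**Step 6**
Reactants: 8; 9, 1-[2,4-bis(benzyloxy)-6-hydroxyphenyl]ethan-1-one
Product: 10, 1-[2,4-bis(benzyloxy)-6-hydroxyphenyl]-3-{(2R,3R)-3-[4-(benzyloxy)-3,5-dimethoxyphenyl]-8-methoxy-2-[(trityloxy)methyl]-2,3-dihydro-1,4-benzodioxin-6-yl}propane-1,3-dione
Conditions: 9 (1.5 equiv), LiHMDS (5 equiv), THF, −78 °C → rt (50 °C if slow); aq NH4Cl
Reagents that add atoms: compound 9, CC(=O)c1c(O)cc(OCc2ccccc2)cc1OCc1ccccc1
Why: In this crossed Claisen condensation the phenoxide/enolate dianion of 9 attacks a non-enolisable, unhindered methyl benzoate, and deprotonation of the resulting diketone drives the reaction.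

**Step 7**
Reactants: 10
Product: 11, 5,7-bis(benzyloxy)-2-{(2R,3R)-3-[4-(benzyloxy)-3,5-dimethoxyphenyl]-2-(hydroxymethyl)-8-methoxy-2,3-dihydro-1,4-benzodioxin-6-yl}-4H-chromen-4-one
Conditions: TsOH·H2O, MeOH/THF (1:1), 60 °C
Reagents that add atoms: none
Why: Acid-catalysed cyclodehydration, the closing stage of a Baker–Venkataraman-type flavone synthesis, can use only the one free ortho OH, and the trityl ether solvolyses (SN1) in the same pot, while any reversible benzylic ionisation would re-close trans under control of C-2.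

**Step 8**
Reactants: 11
Product: 12, palstatin, 5,7-dihydroxy-2-[(2R,3R)-3-(4-hydroxy-3,5-dimethoxyphenyl)-2-(hydroxymethyl)-8-methoxy-2,3-dihydro-1,4-benzodioxin-6-yl]-4H-chromen-4-one
Conditions: H2 (1 atm), 10% Pd/C, THF/MeOH, rt
Reagents that add atoms: none
Why: Catalytic hydrogenolysis cleaves the three primary aryl benzyl ethers much faster than the secondary ring C–O bond or the flavone C2=C3 bond, and it does not touch the stereocentres.

## Compound list
1 | methyl 3-bromo-4-hydroxy-5-methoxybenzoate | COC(=O)c1cc(Br)c(O)c(OC)c1 | starting material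
2 | (4S)-4-benzyl-3-(chloroacetyl)-1,3-oxazolidin-2-one | O=C(CCl)N1[C@@H](Cc2ccccc2)COC1=O | starting material
3 | aryloxyacetyl imide | COC(=O)c1cc(Br)c(OCC(=O)N2[C@@H](Cc3ccccc3)COC2=O)c(OC)c1 | intermediate
4 | 4-(benzyloxy)-3,5-dimethoxybenzaldehyde | COc1cc(C=O)cc(OC)c1OCc1ccccc1 | starting material
5 | Evans-syn aldol adduct (carbinol R, α-carbon S, auxiliary 4S) | COC(=O)c1cc(Br)c(O[C@@H]([C@H](O)c2cc(OC)c(OCc3ccccc3)c(OC)c2)C(=O)N2[C@@H](Cc3ccccc3)COC2=O)c(OC)c1 | intermediate
6 | (1R,2R)-threo 1,3-diol | COC(=O)c1cc(Br)c(O[C@@H]([C@H](O)c2cc(OC)c(OCc3ccccc3)c(OC)c2)CO)c(OC)c1 | intermediate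
7 | (1R,2R) primary trityl ether | COC(=O)c1cc(Br)c(O[C@@H]([C@H](O)c2cc(OC)c(OCc3ccccc3)c(OC)c2)COC(c2ccccc2)(c2ccccc2)c2ccccc2)c(OC)c1 | intermediate
8 | (2R,3R)-trans-benzodioxane methyl ester | COc1cc([C@H]2Oc3cc(C(=O)OC)cc(OC)c3O[C@@H]2COC(c2ccccc2)(c2ccccc2)c2ccccc2)cc(OC)c1OCc1ccccc1 | intermediate
9 | 1-[2,4-bis(benzyloxy)-6-hydroxyphenyl]ethan-1-one | CC(=O)c1c(O)cc(OCc2ccccc2)cc1OCc1ccccc1 | starting material
10 | (2R,3R) 1,3-diketone | COc1cc([C@H]2Oc3cc(C(=O)CC(=O)c4c(O)cc(OCc5ccccc5)cc4OCc4ccccc4)cc(OC)c3O[C@@H]2COC(c2ccccc2)(c2ccccc2)c2ccccc2)cc(OC)c1OCc1ccccc1 | intermediate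
11 | (2R,3R) tri-O-benzylpalstatin | COc1cc([C@H]2Oc3cc(-c4cc(=O)c5c(OCc6ccccc6)cc(OCc6ccccc6)cc5o4)cc(OC)c3O[C@@H]2CO)cc(OC)c1OCc1ccccc1 | intermediate
12 | palstatin | COc1cc([C@H]2Oc3cc(-c4cc(=O)c5c(O)cc(O)cc5o4)cc(OC)c3O[C@@H]2CO)cc(OC)c1O | target

## Summary
Total steps: 8.
Longest linear sequence: 8 (1 → 3 → 5 → 6 → 7 → 8 → 10 → 11 → 12).

**Steps most likely to fail**

1. **Step 5 (Pd C–O closure).**
   - Risk: β-hydride elimination of the secondary benzylic Pd alkoxide would give the ketone plus the debrominated arene. The neighbouring CH2OTr also adds steric hindrance.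
   - Fallback: reverse the polarity of the ring closure. Convert the ArBr of diol 6 to ArOH by Miyaura borylation and H2O2 oxidation. Then form the benzylic C–O bond through the acid-generated p-alkoxybenzyl cation (cat. TsOH or BF3·OEt2, CH2Cl2). Only the benzylic OH ionises, so no trityl group is needed, and the fixed C-2 centre directs closure to the trans isomer.

2. **Step 6 (Claisen condensation on an electron-rich trialkoxybenzoate).**
   - Risk: the condensation may be slow or low-yielding.
   - Fallback: switch to the chalcone construction. Take ester 8 to the aldehyde with LiAlH4 then MnO2. Run a Claisen–Schmidt condensation with 9 (KOH, EtOH), then an I2 (cat.)/DMSO oxidative cyclisation to the flavone. Detritylate with mild acid to rejoin the route at 11.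

3. **Step 2 (aldol with a 2,6-disubstituted aryloxy enolate).**
   - Risk: conversion or diastereoselectivity may be poor.
   - Fallback: drop the auxiliary.
     - O-alkylate 1 with ethyl 2-bromo-3-[4-(benzyloxy)-3,5-dimethoxyphenyl]-3-oxopropanoate.
     - Set both centres by Noyori-type asymmetric transfer hydrogenation with dynamic kinetic resolution (tethered Ru/Rh–TsDPEN, HCO2H/Et3N), which gives the syn α-aryloxy-β-hydroxy ester.
     - Reduce the aliphatic ester selectively with NaBH4 to rejoin the route at 6.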